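The data stem from a simulated flask on assumed constants.

- A unit first: read the north-east run in mM of substrate per minute, not in percent per minute, and call that number the draw.

in all of them: gas 190 mM (held)

| run | substrate | remark | time |
|---|---|---|---|
| north-east | 2 M | run made earlier |  |
| flask | 1.0 M |  | 2.5 h |

north-east run (percent of the substrate charged)

| time / min | substrate / % | mono adduct / % | bis adduct / % |
|---|---|---|---|
| 6.00 | 97.9 | 1.2 | 0.2 |
| 12.0 | 94.6 | 3.5 | 0 |
| 20.0 | 91.1 | 6.2 | 0.2 |
| 25.0 | 88.9 | 8.2 | 0.4 |
| 30.0 | 86.9 | 10.1 | 0.3 |
| 40.0 | 82.2 | 12.9 | 0 |
| 50.0 | 77.7 | 16.9 | 0.6 |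

(each reading ± 0.3 percentage points)

- the numbers in the tables scatter by 0.3 percentage points (one standard deviation)
- at the start none of the gas is in solution

1. amount of substrate in the flask at 2.5 h, in percent of the substrate charged
2. amount of mono adduct in the flask at 2.5 h, in percent of the substrate charged
3. amount of bis adduct in the flask at 2.5 h, in percent of the substrate charged

- Between its first and last readings the north-east substrate falls from 97.9% to 77.7% of 2 M, so the draw reads 9.18 mM min⁻¹. By my reading, that one run can't separate a straight line from a slow first-order curve, so what follows is my commitment, not a proof.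
- Fastest rung: traced back, the line reaches the full charge at 1.43 min, a lag read from the first reading, while gas enters a solution that starts with none.
- Next rung: at this draw, a solution at 190 mM would be emptied in 20.7 min, less than the 50.0 min the run lasted. Gas must therefore keep crossing in, so I take that transfer as the rate-limiting step and keep the draw in mM per minute at half the charge.
- Slowest rung: charge divided by draw is 109 min for this flask, and I call it the clearing time; it is longer than the other rungs but shorter than 150 min. The draw delivers 1.38 M against 1.0 M of substrate, so my reckoning ends the substrate before the asked time and sends a surplus of 0.377 M on towards bis adduct.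
- The forecast differs from my reckoning: “I assume first order, so percent conversion is independent of the charge”, which gives 47.5% substrate, 38% mono adduct and 2.3% bis adduct.
- The flask gives 9.45% substrate, 63.7% mono adduct and 15.5% bis adduct.

    reagent → decomposition product (k = 2.00 × 10⁻⁵ min⁻¹)
    substrate + reagent → other mono adduct + by-product (k = 0.0810 M⁻¹ min⁻¹)
    reagent + other mono adduct → bis adduct + by-product (k = 0.150 M⁻¹ min⁻¹)
    reagent + mono adduct → bis adduct + by-product (k = 0.00970 M⁻¹ min⁻¹)
    substrate + reagent → mono adduct + by-product (k = 0.230 M⁻¹ min⁻¹)
    gas ⇌ reagent, rate k6*(csat - [reagent]) (kL = 0.0550 min⁻¹)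

- This flask reaches 2.5 h at 1.38 clearing times, with 1.06 M of by-product, less than the 1.38 M of the draw, and 0.0901 M of reagent in solution. In the neighbour flask, like this one but charged with 0.60 M of substrate, the clearing time is 65.3 min, so the same 2.5 h is 2.30 clearing times. That flask holds 2.06% substrate, 66.1% mono adduct and 25.2% bis adduct.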